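The target's ring B already exists in (R)-carvone: the carbon bearing the isopropenyl group becomes C5, the isopropenyl carbon becomes C4, the enone methyl becomes the C8 methyl and the carbonyl becomes C9. Ring A is therefore missing three carbons, C1 to C3, between C10 and C4, and the route rests on disconnecting C3–C4. In a single operation an iron hydride delivers a hydrogen atom to the isopropenyl CH2, which thereby becomes the second methyl on C4, and the tertiary C4 radical cyclises onto C3 of an acryloyl group on C10, closing ring A as a trans-decalin. The precursor is 6-methylcarvone carrying that acryloyl group on the methylated carbon, anti to the isopropenyl group.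

Key step: step 4

Numbering: the bicyclic core is numbered as in drimane (C1–C3, C4 with two methyls, C5–H, C6, C7, C8 with one methyl, C9, C10 with the angular methyl; C11 is the carbon on C9; ring A = C1–C5 and C10, ring B = C5–C10). Arene carbons are primed, C1′ on C11. Monocyclic compounds keep carvone numbering (C1 carbonyl, C5 bearing the isopropenyl group, C6 between them).
CIP remark: C5 of carvone is R; once C6 is quaternary it outranks the isopropenyl carbon, so the unchanged spatial arrangement is named 5S from compound 5 onwards, and the acryloyl precursor is (5S,6R).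
Remark: aryl hydrogen sulfates are strong, self-hydrolysing acids, so 23 and 24 are assumed to be handled as sodium or potassium salts, and the free acid as drawn is liberated only at the end by cation exchange.

Step 1
Reactants: 1 (R)-(−)-carvone
Product: 3 (5R,6S)-6-methylcarvone (trans epimer expected to predominate), via carvone lithium dienolate 2 (not isolated)
Conditions: LiN(i-Pr)2 (LDA), THF, −78 °C; MeI, −78 to 0 °C
Reagents that add atoms: iodomethane, CI
Why: Kinetic α′-deprotonation at C6 gives the cross-conjugated dienolate, whose C-methylation (enolate alkylation) should occur mainly anti to the isopropenyl group; the C6 configuration is of no consequence because C6 is made planar again in step 2.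

Step 2
Reactants: 3 (5R,6S)-6-methylcarvone; 4 acrolein
Product: 6 (5S,6R)-6-(1-hydroxyprop-2-en-1-yl)-6-methylcarvone as carbinol epimers, via 6-methylcarvone lithium dienolate 5 (not isolated)
Conditions: LiN(i-Pr)2 (LDA), THF, −78 °C; acrolein, −78 °C; AcOH quench at −78 °C
Reagents that add atoms: none
Why: Kinetic lithium aldol addition (1,2-addition to acrolein) of the tetrasubstituted enolate should take place on the face anti to the pseudo-axial isopropenyl group at C5, which sets the quaternary carbon (later C10) with its methyl syn and the three-carbon chain anti to the isopropenyl group; the carbinol centre is removed in step 3.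

Step 3
Reactants: 6 (5S,6R)-6-(1-hydroxyprop-2-en-1-yl)-6-methylcarvone
Product: 7 (5S,6R)-6-acryloyl-6-methylcarvone
Conditions: Dess–Martin periodinane, CH2Cl2, 0 °C to rt; used without delay
Reagents that add atoms: none
Why: Dess–Martin oxidation of the secondary allylic alcohol should give the vinyl ketone under neutral conditions that avoid retro-aldol cleavage and leave the non-enolisable 1,3-diketone intact.

Step 4
Reactants: 7 (5S,6R)-6-acryloyl-6-methylcarvone
Product: 8 (5S,10R)-4,4,8,10-tetramethyl-trans-decal-7-ene-1,9-dione
Conditions: Fe(acac)3 (30 mol%), PhSiH3 (slow addition), EtOH/ethylene glycol (5:1), 60 °C, 0.02 M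
Reagents that add atoms: none
Why: An iron hydride formed from Fe(acac)3 and PhSiH3 in ethanol transfers a hydrogen atom to the CH2 terminus of the electron-rich 1,1-disubstituted isopropenyl group, which becomes the second C4 methyl and leaves the tertiary C4 radical. This nucleophilic radical adds to the unsubstituted β-carbon C3 of the acryloyl group in a chair-like 6-endo-trig closure that forms the C3–C4 bond and ring A; the α-keto radical at C2 is then reduced by divalent iron to the enolate and protonated by ethanol, which returns trivalent iron. The closest known reaction type is the iron-hydride-initiated reductive coupling of an unactivated alkene with an enone, that is, an intramolecular Giese addition of a tertiary radical. No stereocentre is created, since C4 becomes a gem-dimethyl carbon and the trans ring fusion is already fixed by the anti relationship of the C5 and C10 substituents set in step 2. The step needs hydrogen-atom transfer to the isopropenyl group in preference to the two electron-poor enone alkenes, which alkene electronics should secure, and 6-endo closure at C3 in preference to 5-exo attack at C2, which the polarity match of the radical with the enone β-carbon, the unhindered terminus and the stabilised α-keto radical should secure; dilution and slow silane addition are meant to suppress simple reduction.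

Step 5
Reactants: 8 (5S,10R)-4,4,8,10-tetramethyl-trans-decal-7-ene-1,9-dione
Product: 10 (5S,10R)-4,4,8,10-tetramethyl-9-oxo-trans-decala-1,7-dien-1-yl trifluoromethanesulfonate, via potassium C1-enolate 9 (not isolated)
Conditions: KN(SiMe3)2 (KHMDS), THF, −78 °C; PhNTf2, −78 °C to rt
Reagents that add atoms: N-phenylbis(trifluoromethanesulfonimide), FC(F)(F)S(=O)(=O)N(c1ccccc1)S(=O)(=O)C(F)(F)F
Why: The saturated C1 ketone can enolise only towards C2 and should be deprotonated kinetically in preference to the γ-position of the C9 enone, and O-sulfonylation of the enolate (enol triflate formation) uses no nucleophile that could open the 1,3-diketone by retro-Claisen cleavage.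

Step 6
Reactants: 10 (5S,10R)-4,4,8,10-tetramethyl-9-oxo-trans-decala-1,7-dien-1-yl trifluoromethanesulfonate
Product: 11 (5S,10S)-4,4,8,10-tetramethyl-trans-decala-1,7-dien-9-one
Conditions: Pd(OAc)2 (cat.), PPh3, HCO2H, Et3N, DMF, 60 °C
Reagents that add atoms: none
Why: Palladium-catalysed formate reduction of the enol triflate (oxidative addition to zerovalent palladium, formate exchange, decarboxylation, reductive elimination) should replace C1–O by C1–H and tolerate the enone, which completes the removal of the C1 oxygen.

Step 7
Reactants: 11 (5S,10S)-4,4,8,10-tetramethyl-trans-decala-1,7-dien-9-one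
Product: 12 (5S,8S,10S)-4,4,8,10-tetramethyl-trans-decalin-9-one
Conditions: H2 (1 atm), Pd/C, EtOAc, rt
Reagents that add atoms: none
Why: Heterogeneous hydrogenation should saturate C1=C2 and add hydrogen to C7=C8 from the α-face, opposite to the axial β-methyl groups on C10 and C4, so that the C8 methyl ends up β (8S); the neutral medium is chosen so that this kinetic, axial methyl next to the ketone does not epimerise.

Step 8
Reactants: 13 2,4,5-trihydroxybenzaldehyde
Product: 14 4,5-bis(allyloxy)-2-hydroxybenzaldehyde
Conditions: allyl bromide (2.1 equiv), K2CO3 (2.1 equiv), DMF, rt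
Reagents that add atoms: allyl bromide, C=CCBr
Why: Williamson etherification should occur at the 4- and 5-hydroxyl groups, because the 2-hydroxyl group is held in a hydrogen bond to the aldehyde and its phenoxide is the poorest nucleophile.

Step 9
Reactants: 14 4,5-bis(allyloxy)-2-hydroxybenzaldehyde
Product: 15 4,5-bis(allyloxy)-2-(methoxymethoxy)benzaldehyde
Conditions: MOMCl, i-Pr2NEt, CH2Cl2, 0 °C to rt
Reagents that add atoms: chloromethyl methyl ether, COCCl
Why: O-Alkylation of the remaining phenol to its methoxymethyl acetal gives a group that tolerates hydride and organomagnesium reagents and can later be removed without touching the allyl ethers.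

Step 10
Reactants: 15 4,5-bis(allyloxy)-2-(methoxymethoxy)benzaldehyde
Product: 16 [4,5-bis(allyloxy)-2-(methoxymethoxy)phenyl]methanol
Conditions: NaBH4, MeOH, 0 °C
Reagents that add atoms: none
Why: Borohydride reduction of the aryl aldehyde to the benzylic alcohol is chemoselective in the presence of the acetal and the allyl ethers.

Step 11
Reactants: 16 [4,5-bis(allyloxy)-2-(methoxymethoxy)phenyl]methanol
Product: 17 1,2-bis(allyloxy)-4-(chloromethyl)-5-(methoxymethoxy)benzene
Conditions: PPh3, N-chlorosuccinimide, THF, 0 °C to rt; used at once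
Reagents that add atoms: N-chlorosuccinimide, ClN1C(=O)CCC1=O
Why: Chlorination through the alkoxyphosphonium salt (Appel-type reaction) runs under neutral conditions, so the acid-labile methoxymethyl group and the solvolysis-prone, electron-rich benzylic chloride should survive.

Step 12
Reactants: 12 (5S,8S,10S)-4,4,8,10-tetramethyl-trans-decalin-9-one; 17 1,2-bis(allyloxy)-4-(chloromethyl)-5-(methoxymethoxy)benzene
Product: 19 (5S,8S,9S,10S)-9-{[4,5-bis(allyloxy)-2-(methoxymethoxy)phenyl]methyl}-4,4,8,10-tetramethyl-trans-decalin-9-ol, via arylmethylmagnesium chloride 18 (not isolated)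
Conditions: 17, Mg turnings, THF, 0 °C (slow addition); then 12 precomplexed with LaCl3·2LiCl, THF, 0 °C to rt; aq. NH4Cl
Reagents that add atoms: none
Why: Lanthanide-promoted Grignard 1,2-addition of the benzylic organomagnesium reagent to the hindered ketone should outrun enolisation (which would endanger C8), and the nucleophile should enter axially from the α-face, anti to the two β-axial methyl groups on C8 and C10, which sets C9 with the hydroxyl group β (equatorial) and the arylmethyl group α.

Step 13
Reactants: 19 (5S,8S,9S,10S)-9-{[4,5-bis(allyloxy)-2-(methoxymethoxy)phenyl]methyl}-4,4,8,10-tetramethyl-trans-decalin-9-ol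
Product: 20 (5S,8S,10S)-9-{(E)-[4,5-bis(allyloxy)-2-(methoxymethoxy)phenyl]methylidene}-4,4,8,10-tetramethyl-trans-decalin
Conditions: Burgess reagent (methyl N-(triethylammoniosulfonyl)carbamate), toluene, 60 °C
Reagents that add atoms: none
Why: Syn-elimination of the derived sulfamate (Burgess dehydration) can only use a C11 hydrogen, because C10 carries none and the C8 hydrogen is trans to the equatorial C9 oxygen, and the transition state with the aryl group turned away from the quaternary C10 should give the E alkene (aryl syn to C8) without touching C8.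

Step 14
Reactants: 20 (5S,8S,10S)-9-{(E)-[4,5-bis(allyloxy)-2-(methoxymethoxy)phenyl]methylidene}-4,4,8,10-tetramethyl-trans-decalin
Product: 21 4,5-bis(allyloxy)-2-{(E)-[(5S,8S,10S)-4,4,8,10-tetramethyl-trans-decalin-9-ylidene]methyl}phenol
Conditions: PPTS (0.3 equiv), MeOH, 60 °C
Reagents that add atoms: none
Why: Acid-catalysed transacetalisation with methanol should cleave the aryl methoxymethyl ether and spare the allyl ethers, and the weak pyridinium acid is chosen so that the electron-rich styrene is not protonated.

Step 15
Reactants: 21 4,5-bis(allyloxy)-2-{(E)-[(5S,8S,10S)-4,4,8,10-tetramethyl-trans-decalin-9-ylidene]methyl}phenol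
Product: 22 2,3-bis(allyloxy)-6-hydroxy-5-{(E)-[(5S,8S,10S)-4,4,8,10-tetramethyl-trans-decalin-9-ylidene]methyl}benzaldehyde
Conditions: MgCl2, Et3N, paraformaldehyde, MeCN, reflux
Reagents that add atoms: paraformaldehyde (source of formaldehyde), C=O
Why: Magnesium-phenoxide-directed ortho-formylation (hydroxymethylation inside the magnesium chelate, then hydride transfer to a second formaldehyde) can only reach C3′, the single free position ortho to the phenol, a pattern known for phenols whose ortho position is flanked by an alkoxy group.

Step 16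
Reactants: 22 2,3-bis(allyloxy)-6-hydroxy-5-{(E)-[(5S,8S,10S)-4,4,8,10-tetramethyl-trans-decalin-9-ylidene]methyl}benzaldehyde
Product: 23 3,4-bis(allyloxy)-2-formyl-6-{(E)-[(5S,8S,10S)-4,4,8,10-tetramethyl-trans-decalin-9-ylidene]methyl}phenyl hydrogen sulfate (handled as its sodium salt)
Conditions: SO3·pyridine (excess), pyridine, 60 °C; then aq. NaHCO3
Reagents that add atoms: sulfur trioxide–pyridine complex, [O-]S(=O)(=O)[n+]1ccccc1
Why: O-Sulfonation by the sulfur trioxide–amine complex should take place at the only free hydroxyl group, with heat and excess reagent overcoming its hydrogen bond to the neighbouring aldehyde.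

Step 17
Reactants: 23 3,4-bis(allyloxy)-2-formyl-6-{(E)-[(5S,8S,10S)-4,4,8,10-tetramethyl-trans-decalin-9-ylidene]methyl}phenyl hydrogen sulfate
Product: 24 2-formyl-3,4-dihydroxy-6-{(E)-[(5S,8S,10S)-4,4,8,10-tetramethyl-trans-decalin-9-ylidene]methyl}phenyl hydrogen sulfate (CNP0149861.1)
Conditions: Pd(PPh3)4 (cat.), K2CO3, degassed MeOH, 40 °C, under argon; then H+-form cation-exchange resin, MeOH/H2O, 0 °C
Reagents that add atoms: none
Why: Allyl transfer from the two aryl allyl ethers to methanol through π-allylpalladium intermediates (zerovalent palladium catalysis) should free the catechol under mildly basic conditions that leave the aryl sulfate, the aldehyde and the trisubstituted alkene untouched, and cation exchange then gives the free hydrogen sulfate.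

Compound list
1 | (R)-(−)-carvone [(5R)-2-methyl-5-(prop-1-en-2-yl)cyclohex-2-en-1-one] | CC1=CC[C@H](CC1=O)C(C)=C | starting material
2 | carvone lithium dienolate (O–Li on C1; C1=C6 and C2=C3; 5R) | CC1=CC[C@H](C=C1O[Li])C(C)=C | intermediate (not isolated)
3 | (5R,6S)-2,6-dimethyl-5-(prop-1-en-2-yl)cyclohex-2-en-1-one (trans-6-methylcarvone; any cis epimer converges in step 2) | CC1=CC[C@H]([C@H](C)C1=O)C(C)=C | intermediate
4 | acrolein (prop-2-enal) | C=CC=O | starting material
5 | 6-methylcarvone lithium dienolate (O–Li on C1; C1=C6 and C2=C3; 5S) | CC1=CC[C@H](C(C)=C1O[Li])C(C)=C | intermediate (not isolated)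
6 | (5S,6R)-6-(1-hydroxyprop-2-en-1-yl)-2,6-dimethyl-5-(prop-1-en-2-yl)cyclohex-2-en-1-one (both carbinol epimers; hydroxyallyl group anti to isopropenyl) | CC1=CC[C@H]([C@](C)(C(O)C=C)C1=O)C(C)=C | intermediate
7 | (5S,6R)-2,6-dimethyl-6-(prop-2-enoyl)-5-(prop-1-en-2-yl)cyclohex-2-en-1-one (6-acryloyl-6-methylcarvone; acryloyl anti to isopropenyl) | CC1=CC[C@H]([C@](C)(C(=O)C=C)C1=O)C(C)=C | intermediate
8 | (5S,10R)-4,4,8,10-tetramethyl-trans-decal-7-ene-1,9-dione [(4aS,8aR)-2,5,5,8a-tetramethyl-4,4a,5,6,7,8a-hexahydronaphthalene-1,8-dione] | CC1=CC[C@H]2C(C)(C)CCC(=O)[C@]2(C)C1=O | intermediate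
9 | potassium C1-enolate of 8 (O–K on C1; C1=C2) | CC1=CC[C@H]2C(C)(C)CC=C(O[K])[C@]2(C)C1=O | intermediate (not isolated)
10 | (5S,10R)-4,4,8,10-tetramethyl-9-oxo-trans-decala-1,7-dien-1-yl trifluoromethanesulfonate | CC1=CC[C@H]2C(C)(C)CC=C(OS(=O)(=O)C(F)(F)F)[C@]2(C)C1=O | intermediate
11 | (5S,10S)-4,4,8,10-tetramethyl-trans-decala-1,7-dien-9-one | CC1=CC[C@H]2C(C)(C)CC=C[C@]2(C)C1=O | intermediate
12 | (5S,8S,10S)-4,4,8,10-tetramethyl-trans-decalin-9-one (C8 methyl β; cis to the C10 methyl) | C[C@H]1CC[C@H]2C(C)(C)CCC[C@]2(C)C1=O | intermediate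
13 | 2,4,5-trihydroxybenzaldehyde | O=Cc1cc(O)c(O)cc1O | starting material
14 | 4,5-bis(allyloxy)-2-hydroxybenzaldehyde | O=Cc1cc(OCC=C)c(OCC=C)cc1O | intermediate
15 | 4,5-bis(allyloxy)-2-(methoxymethoxy)benzaldehyde | O=Cc1cc(OCC=C)c(OCC=C)cc1OCOC | intermediate
16 | [4,5-bis(allyloxy)-2-(methoxymethoxy)phenyl]methanol | OCc1cc(OCC=C)c(OCC=C)cc1OCOC | intermediate
17 | 1,2-bis(allyloxy)-4-(chloromethyl)-5-(methoxymethoxy)benzene | ClCc1cc(OCC=C)c(OCC=C)cc1OCOC | intermediate
18 | [4,5-bis(allyloxy)-2-(methoxymethoxy)phenyl]methylmagnesium chloride | Cl[Mg]Cc1cc(OCC=C)c(OCC=C)cc1OCOC | intermediate (not isolated)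
19 | (5S,8S,9S,10S)-9-{[4,5-bis(allyloxy)-2-(methoxymethoxy)phenyl]methyl}-4,4,8,10-tetramethyl-trans-decalin-9-ol (hydroxyl β; arylmethyl α) | C[C@H]1CC[C@H]2C(C)(C)CCC[C@]2(C)[C@]1(O)Cc1cc(OCC=C)c(OCC=C)cc1OCOC | intermediate
20 | (5S,8S,10S)-9-{(E)-[4,5-bis(allyloxy)-2-(methoxymethoxy)phenyl]methylidene}-4,4,8,10-tetramethyl-trans-decalin (aryl syn to C8) | C[C@H]1CC[C@H]2C(C)(C)CCC[C@]2(C)/C1=C/c1cc(OCC=C)c(OCC=C)cc1OCOC | intermediate
21 | 4,5-bis(allyloxy)-2-{(E)-[(5S,8S,10S)-4,4,8,10-tetramethyl-trans-decalin-9-ylidene]methyl}phenol | C[C@H]1CC[C@H]2C(C)(C)CCC[C@]2(C)/C1=C/c1cc(OCC=C)c(OCC=C)cc1O | intermediate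
22 | 2,3-bis(allyloxy)-6-hydroxy-5-{(E)-[(5S,8S,10S)-4,4,8,10-tetramethyl-trans-decalin-9-ylidene]methyl}benzaldehyde | C[C@H]1CC[C@H]2C(C)(C)CCC[C@]2(C)/C1=C/c1cc(OCC=C)c(OCC=C)c(C=O)c1O | intermediate
23 | 3,4-bis(allyloxy)-2-formyl-6-{(E)-[(5S,8S,10S)-4,4,8,10-tetramethyl-trans-decalin-9-ylidene]methyl}phenyl hydrogen sulfate (handled as sodium salt) | C[C@H]1CC[C@H]2C(C)(C)CCC[C@]2(C)/C1=C/c1cc(OCC=C)c(OCC=C)c(C=O)c1OS(=O)(=O)O | intermediate
24 | 2-formyl-3,4-dihydroxy-6-{(E)-[(5S,8S,10S)-4,4,8,10-tetramethyl-trans-decalin-9-ylidene]methyl}phenyl hydrogen sulfate (CNP0149861.1) | C[C@H]1CC[C@H]2C(C)(C)CCC[C@]2(C)/C1=C/c1cc(O)c(O)c(C=O)c1OS(=O)(=O)O | target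

Total step count: 17. Longest linear sequence: 13 steps (steps 1–7 and 12–17); the arene branch (steps 8–11) has 4 steps.

Steps most likely to fail

Step 12 (addition of 18 to 12). What may go wrong: self-coupling of the benzylic halide during magnesium insertion, enolisation of the ketone by the organometallic with loss of the C8 configuration, or no addition at the crowded carbonyl. Fallback, from 12 back to 20: the polarity is reversed, so that C9 becomes the nucleophile and the arene arrives as aldehyde 15. Enolisation of 12 towards C8 (KN(SiMe3)2, THF, −78 °C) and trapping with PhNTf2 would give the C9 enol triflate F1. Nozaki–Hiyama–Kishi coupling of F1 with 15 (CrCl2 in excess, NiCl2 cat., DMF, rt) would give the allylic benzylic alcohol F2 as two C11 epimers, which would be separated. Mitsunobu displacement of the suitable epimer with 2-nitrobenzenesulfonylhydrazide (PPh3, diethyl azodicarboxylate, THF, −30 °C) would give the N-allylic sulfonylhydrazine F3, which on warming would lose 2-nitrobenzenesulfinic acid to form the allylic diazene F4. Suprafacial retro-ene loss of N2 from F4 would move the double bond to C9=C11 and place hydrogen on C8, giving 20. The hydrogen goes to the face that carries the diazene, so the epimer used is the one whose diazene lies on the α-face when the aryl group is syn to C8; the other epimer would be recycled by oxidation and reduction. Because C8 is planar in F1 and is re-created in the last event, this detour would also repair a poor facial course of step 7.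

Step 4 (key step). What may go wrong: hydrogen-atom transfer to the acryloyl alkene (simple conjugate reduction) or oligomerisation of the vinyl ketone outrunning cyclisation. Fallback, from 6 back to 8: the same C4 radical would be generated from a preformed halide and not by hydrogen-atom transfer. Markovnikov addition of HBr (1 equiv, CH2Cl2/AcOH, −20 °C, dark) to the isopropenyl group of 6 would give the tertiary bromide F5. Dess–Martin oxidation would give the bromo enedione F6. Slow addition of Bu3SnH with AIBN (benzene, 80 °C, high dilution) would abstract bromine and close ring A by the same 6-endo Giese addition, giving 8.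

Step 15 (formylation). What may go wrong: slow hydroxymethylation at the crowded position between the phenol and the allyloxy group, with stalling before the hydride transfer. Fallback, from 21 back to 22: boronate-templated ortho-hydroxymethylation (PhB(OH)2, paraformaldehyde, cat. EtCO2H, toluene, reflux with water removal) would give the 2-phenyl-1,3,2-benzodioxaborin F7. Mild aqueous hydrolysis would give the salicyl alcohol F8, and MnO2 (CH2Cl2, rt) would oxidise its benzylic alcohol to the aldehyde 22.

Further compounds
F1 | step 12 | (5S,10S)-4,4,8,10-tetramethyl-trans-decal-8-en-9-yl trifluoromethanesulfonate (C8=C9 enol triflate) | CC=1CC[C@H]2C(C)(C)CCC[C@]2(C)C=1OS(=O)(=O)C(F)(F)F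
F2 | step 12 | [4,5-bis(allyloxy)-2-(methoxymethoxy)phenyl][(5S,10S)-4,4,8,10-tetramethyl-trans-decal-8-en-9-yl]methanol (C11 epimers) | CC=1CC[C@H]2C(C)(C)CCC[C@]2(C)C=1C(O)c1cc(OCC=C)c(OCC=C)cc1OCOC
F3 | step 12 | N-allylic N-(2-nitrophenylsulfonyl)hydrazine derived from F2 (nitrogen on C11) | CC=1CC[C@H]2C(C)(C)CCC[C@]2(C)C=1C(N(N)S(=O)(=O)c1ccccc1[N+](=O)[O-])c1cc(OCC=C)c(OCC=C)cc1OCOC
F4 | step 12 | allylic diazene on C11 | CC=1CC[C@H]2C(C)(C)CCC[C@]2(C)C=1C(N=N)c1cc(OCC=C)c(OCC=C)cc1OCOC
F5 | step 4 | (5R,6R)-5-(2-bromopropan-2-yl)-6-(1-hydroxyprop-2-en-1-yl)-2,6-dimethylcyclohex-2-en-1-one (carbinol epimers) | CC1=CC[C@H]([C@](C)(C(O)C=C)C1=O)C(C)(C)Br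
F6 | step 4 | (5R,6R)-5-(2-bromopropan-2-yl)-2,6-dimethyl-6-(prop-2-enoyl)cyclohex-2-en-1-one | CC1=CC[C@H]([C@](C)(C(=O)C=C)C1=O)C(C)(C)Br
F7 | step 15 | 2-phenyl-4H-1,3,2-benzodioxaborin spanning O2′ and a new CH2 on C3′ of 21 | C[C@H]1CC[C@H]2C(C)(C)CCC[C@]2(C)/C1=C/c1cc(OCC=C)c(OCC=C)c3COB(c4ccccc4)Oc13
F8 | step 15 | 3,4-bis(allyloxy)-2-(hydroxymethyl)-6-{(E)-[(5S,8S,10S)-4,4,8,10-tetramethyl-trans-decalin-9-ylidene]methyl}phenol | C[C@H]1CC[C@H]2C(C)(C)CCC[C@]2(C)/C1=C/c1cc(OCC=C)c(OCC=C)c(CO)c1O
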